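# Proposed total synthesis of CNP0494338.1

## Structural features

The target is a 3‑acyl‑4‑hydroxy‑2(1H)‑pyridone. Its C3 carries a ketone that is bonded to C2 of a trans‑fused 1,2,4a,5,6,7,8,8a‑octahydronaphthalene (rings A and B), and its C5 is bonded to the fully substituted C1' of a cyclohexane. The decalin holds five stereocentres: C1 (E‑propenyl), C2 (acyl), C8a and C4a are contiguous around ring A, and C7 (methyl) lies remote in ring B. All substituents are equatorial, with C1/C2 trans and the ring fusion trans, and ring A also contains the trisubstituted C3=C4 alkene bearing the C4 methyl group. The cyclohexane holds four contiguous stereocentres, C1' (tertiary OH), C2'/C3' (epoxide) and C4' (secondary OH). The two hydroxyls are cis to each other and anti to the epoxide oxygen, so the pyridyl group is syn to the epoxide, which is the opposite of what carbonyl addition next to an existing epoxide delivers. Fragile points are the epoxide flanked by two carbinols (migration under base, opening or semipinacol shift under acid), the ionisable tertiary pyridyl carbinol, and C2–H, which is α to the ketone and allylic and can epimerise or let the alkene move into conjugation. The real difficulty is that the two stereochemical clusters (5 + 4 centres) are separated by an achiral heteroaromatic ring and cannot control each other, so each half must be made as a single enantiomer and the pyridone unmasked last without disturbing the epoxide. The key step exploits ring A: C1 and C2 are vicinal, trans and each carries a carbon substituent at the carbonyl oxidation level, and C4 (para to C1) can be an oxygenated carbon. That pattern is the retron of a [4+2] between a 2‑silyloxybutadiene (C3, C4, C4a, C8a) and an E‑4‑oxobut‑2‑enoate (C1, C2).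

## Logic of the disconnections

**33 ⇒ 32.** No skeletal bond is cut; two O–Si bonds on the carbinols and two O–C bonds of the pyridine ethers are traced back. The pyridone is carried as an aromatic 2,4‑dialkoxypyridine that tolerates organolithium chemistry, and all four masks are fluoride‑labile so that neither acid nor free alkoxide meets the epoxide. The end‑game shrinks to one operation. The forward step must remove four groups under buffered fluoride without epoxide migration.

**32 ⇒ 31 ⇒ 29 + 15.** The bond between pyridine C3 and the carbonyl carbon is cut. It is the only bond joining the two stereochemical domains, and it pairs a carbon flanked by two alkoxy groups (a stable aryl anion) with a carbonyl electrophile. The gain is full convergence. The forward step needs a hindered aryllithium to add to an enolisable, α‑branched aldehyde faster than it deprotonates it; the new carbinol centre is then erased by oxidation.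

**15 ⇒ 14 ⇒ 13 ⇒ 12 ⇒ 10.** The C4–CH3 bond is cut and the aldehyde is traced to the ester. A methyl‑bearing trisubstituted alkene is the retron of an enol triflate cross‑coupling, and the C4 ketone it requires is the activating group for building ring B. The demand is kinetic enolisation of 10 toward C3 and not toward the ring‑fusion carbon C4a.

**10 ⇒ 9 ⇒ 8 ⇒ 6 + 7.** Bonds C8a–C8 and C4a–C5 are cut (ring B), and the C7–H bond is traced to an alkene. Isoprene supplies C5–C8 and the methyl group in one step and leaves a monocyclic enone. The forward sequence must add the diene anti to the C1 substituent with the methyl ending on C7, epimerise C4a to the trans fusion, and reduce only the trisubstituted alkene with the methyl ending equatorial.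

**6 ⇒ 5 ⇒ 4.** The C4a=C8a unsaturation is traced to the silyl enol ether, and the propenyl Cα=Cβ bond is cut to an aldehyde. The enol ether left by the cycloaddition fixes where the enone forms, and the aldehyde is the natural residue of the dienophile. The demand is an E‑selective olefination that does not epimerise the α‑formyl centre.

**4 ⇒ 2 + 3 (key).** Bonds C1–C8a and C2–C3 are cut. This is where absolute configuration enters the decalin: two achiral, simple partners give ring A with C1 and C2 set. The demand is catalyst control of the face and aldehyde‑over‑ester activation for the regiochemistry.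

**2 ⇒ 1.** The O–Si bond is cut; one silylation of a commodity enone.

**29 ⇒ 28 ⇒ 25 ⇒ 24.** The C3–Br bond, then one epoxide C–O bond (to a cis‑diol), then both diol C–O bonds (to an alkene) are cut. Peracid epoxidation is avoided because of the pyridine nitrogen; osmylation anti to both allylic silyloxy groups puts the oxygens on the correct face. The demand is net retention in the diol‑to‑epoxide conversion.

**24 ⇒ 21 + 19.** The bond between pyridine C5 and C1' is cut. The aryl group must enter before any oxygen sits on C2', since addition next to an existing C2' oxygen would come anti to it. The gain is a chiral enone with one stereocentre. The demand is addition anti to the C4' silyloxy group.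

**19 ⇒ 18 ⇒ 17 ⇒ 16 and 21 ⇒ 20.** The C4' stereocentre is traced to a prochiral enone ketal by asymmetric transfer hydrogenation, and the two pyridine C–O bonds to chlorides by nucleophilic aromatic substitution. Both end at catalogue compounds.

## Other disconnections considered

**Alternative 1:** The cut is the pair of C–O bonds at C1' and C4'. The forward key step is a photosensitised singlet‑oxygen [4+2] across the diene of the pyridyl dihydrodiol acetonide A2 (from the microbial dihydrodiol A1 by acetonide formation and cross‑coupling), giving endoperoxide A3 anti to the acetonide.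
- In its favour: the concerted addition makes the cis‑1,4 relation at C1'/C4' a consequence of mechanism; A1 already has the C2'/C3' configuration required; the O–O bridge masks both carbinols while the remaining alkene is reduced and the diol converted to the epoxide.
- Against it here: it solves only the western half; a benzylic peroxide must survive several steps including acetonide removal; the cis‑diol must still be turned into the epoxide with retention.
- Comparison: on control of C1' it is better than the chosen plan, which relies on 1,4‑induction in step 16. On step count for the fragment it is equal (about eight operations). It is weaker on handling (peroxides, photochemistry). It does not compete with the chosen key step, which concerns ring A, and is used below as the fallback for step 16.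

**Alternative 2:** The cuts are N1–C2 and C3–C4 of the pyridone. Thermolysis of dioxinone A4 releases acylketene A5, which acylates the nitrogen of enamino ester A6; base then closes C3 onto the ester (Dieckmann) to give the bis‑silyl ether A7.
- In its favour: no pyridine protecting groups, no organolithium union, no carbinol oxidation, and a final step that is only desilylation. On the end‑game it is better than the chosen plan.
- Against it here: A6 needs a quaternary carbinol α to an acrylate, which meets the same facial problem as aryl addition but without a robust aromatic carrier; heat followed by alkoxide base puts C2 and the epoxide at greater risk; A4 costs about three extra steps from 13.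
- Comparison: convergence is equal and the overall count about equal. The chosen plan is safer for C2 because its union is run at −78 °C.

**Alternative 3:** The cuts are C8a–C1 and C4=C4a. 4‑Methylcyclohexanone A8, activated with a chiral amine, adds through one enantiotopic α‑carbon to the propenyl‑bearing carbon of dienyl keto ester A9, and aldol condensation closes ring A to give octalone A10.
- In its favour: ring B, the C7 methyl and the C4 methyl are bought; three stereocentres and a ring form in one operation; no chemoselective alkene reduction is needed. On step economy to the bicycle, and on C7, it is better than the chosen plan.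
- Against it here: the desymmetrisation is controlled from a centre four bonds away with no well‑tested model; A9 can react 1,6 as well as 1,4; C1/C8a arise from an open transition state; A10 has the wrong pattern in ring A (C3 ketone, C4=C4a), so a reductive 1,3‑transposition must later set C4a.
- Comparison: the chosen plan is about four steps longer to the decalin, but its absolute configuration comes from a reaction class with a dependable model and each later centre is set under substrate control. The two are equal in relying on the equatorial preference at C2.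

Key step: step 2

Remarks on the chemistry:
- The (S) catalyst in step 2 is assigned from the formyl C–H···O binding model; the (R) catalyst is equally available if the sense proves opposite.
- Compounds 3, 7, 16, 20 and the sulfone of step 3 are taken as catalogue items.
- Atom‑by‑atom comparison shows that the (1R,6R) adduct 4 carries C1 and C2 of 33 unchanged; later CIP labels change only because substituent priorities change.

## Route

Step 1
Reactants: 1 but‑3‑en‑2‑one (methyl vinyl ketone)
Product: 2 2‑[(triisopropylsilyl)oxy]buta‑1,3‑diene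
Conditions: TIPSOTf, Et3N, CH2Cl2, 0 °C → rt
Reagents that add atoms: triisopropylsilyl trifluoromethanesulfonate, CC(C)[Si](C(C)C)(C(C)C)OS(=O)(=O)C(F)(F)F
Why: Soft enolisation and O‑silylation of the methyl ketone gives the cross‑conjugated silyloxydiene; the bulky silyl group makes it isolable and slows Mukaiyama‑type side reactions in step 2.

Step 2
Reactants: 2 2‑[(triisopropylsilyl)oxy]buta‑1,3‑diene; 3 ethyl (2E)‑4‑oxobut‑2‑enoate
Product: 4 ethyl (1R,6R)‑6‑formyl‑3‑[(triisopropylsilyl)oxy]cyclohex‑3‑ene‑1‑carboxylate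
Conditions: (S)‑3,3‑diphenyl‑1‑(2‑methylphenyl)tetrahydro‑1H,3H‑pyrrolo[1,2‑c][1,3,2]oxazaborole (20 mol%), (CF3SO2)2NH (18 mol%), CH2Cl2, −78 → −40 °C; Et3N quench
Reagents that add atoms: none
Why: The N‑protonated oxazaborolidine binds the formyl oxygen of 3 syn to the formyl hydrogen, which is held by a C–H···O contact to the ring oxygen, whereas the ester carbonyl is the less organised site, so the aldehyde complex carries the reaction. Activation through the aldehyde makes the ester‑bearing carbon the electrophilic terminus; the enol‑ether CH2 of 2 bonds there first (C2–C3) and the vinyl terminus then bonds to the formyl‑bearing carbon (C1–C8a) in one concerted, asynchronous, suprafacial [4+2] event. The closest known reaction type is the oxazaborolidinium‑catalysed enantioselective Diels–Alder reaction of 2‑silyloxybutadienes with enals and fumarates. Ring A is closed by intermolecular cycloaddition with both σ‑bonds formed on one face of each partner, so no stepwise ring‑closure mode is involved. The trans C1/C2 relation copies the E geometry of 3. Both centres take their absolute configuration from the catalyst: in the s‑trans complex one face of the alkene is stacked against a phenyl group of the diphenylprolinol unit and the diene enters from the open face, which for the (S) catalyst is the face leading to (1R,6R)‑4. The step needs regioselectivity (silyloxy carbon para to the formyl‑bearing carbon), enantioselectivity and survival of the enol ether; these are secured by aldehyde‑over‑ester activation, the bound‑aldehyde geometry, the robust triisopropylsilyl group and a cold non‑aqueous quench that also protects the α‑formyl centre.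

Step 3
Reactants: 4 ethyl (1R,6R)‑6‑formyl‑3‑[(triisopropylsilyl)oxy]cyclohex‑3‑ene‑1‑carboxylate
Product: 5 ethyl (1R,6S)‑6‑[(1E)‑prop‑1‑en‑1‑yl]‑3‑[(triisopropylsilyl)oxy]cyclohex‑3‑ene‑1‑carboxylate
Conditions: 5‑(ethylsulfonyl)‑1‑phenyl‑1H‑tetrazole, KN(SiMe3)2, DME, −60 °C; then 4, −60 °C → rt; aq. NH4Cl
Reagents that add atoms: 5‑(ethylsulfonyl)‑1‑phenyl‑1H‑tetrazole, CCS(=O)(=O)c1nnnn1-c1ccccc1
Why: Julia–Kocienski olefination; the pre‑metalated phenyltetrazolyl sulfone adds to the aldehyde faster than it enolises it, and Smiles rearrangement followed by anti elimination of SO2 and tetrazolate should give the E‑propenyl group with C1 untouched.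

Step 4
Reactants: 5 ethyl (1R,6S)‑6‑[(1E)‑prop‑1‑en‑1‑yl]‑3‑[(triisopropylsilyl)oxy]cyclohex‑3‑ene‑1‑carboxylate
Product: 6 ethyl (1R,2R)‑5‑oxo‑2‑[(1E)‑prop‑1‑en‑1‑yl]cyclohex‑3‑ene‑1‑carboxylate
Conditions: Pd(OAc)2 (1.1 equiv), MeCN, 40 °C
Reagents that add atoms: none
Why: Saegusa–Ito oxidation; divalent palladium exchanges with the silyl enol ether to a C4a‑bound palladium enolate, and β‑hydride elimination can only occur from C8a, so the enone forms regiospecifically as C4(=O)–C4a=C8a without base.

Step 5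
Reactants: 6 ethyl (1R,2R)‑5‑oxo‑2‑[(1E)‑prop‑1‑en‑1‑yl]cyclohex‑3‑ene‑1‑carboxylate; 7 2‑methylbuta‑1,3‑diene (isoprene)
Product: 8 ethyl (1R,2R,4aR,8aR)‑7‑methyl‑4‑oxo‑1‑[(1E)‑prop‑1‑en‑1‑yl]‑1,2,3,4,4a,5,8,8a‑octahydronaphthalene‑2‑carboxylate (cis‑fused)
Conditions: EtAlCl2 (0.5 equiv), 7 (10 equiv), toluene, −20 °C → rt
Reagents that add atoms: none
Why: Lewis‑acid‑catalysed Diels–Alder reaction of a 4‑substituted cyclohexenone; the more nucleophilic CH2 of isoprene bonds to the β‑carbon C8a ("para" rule, methyl on C7), the diene approaches anti to the pseudo‑equatorial C1 propenyl group (setting C8a), and suprafacial addition gives the cis fusion.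

Step 6
Reactants: 8 cis‑fused octalone (as above)
Product: 9 ethyl (1R,2R,4aS,8aR)‑7‑methyl‑4‑oxo‑1‑[(1E)‑prop‑1‑en‑1‑yl]‑1,2,3,4,4a,5,8,8a‑octahydronaphthalene‑2‑carboxylate (trans‑fused)
Conditions: DBU (0.2 equiv), toluene, rt
Reagents that add atoms: none
Why: Base‑mediated epimerisation at C4a (α to the C4 ketone) through the enolate; the trans‑fused isomer with all substituents equatorial is the thermodynamic product, and residual cis isomer can be resubmitted.

Step 7
Reactants: 9 trans‑fused octalone (as above)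
Product: 10 ethyl (1R,2R,4aS,7S,8aR)‑7‑methyl‑4‑oxo‑1‑[(1E)‑prop‑1‑en‑1‑yl]decahydronaphthalene‑2‑carboxylate
Conditions: Mn(dpm)3 [tris(2,2,6,6‑tetramethylheptane‑3,5‑dionato)manganese] (10 mol%), PhSiH3, t‑BuOOH, i‑PrOH, rt
Reagents that add atoms: none
Why: Metal‑hydride hydrogen‑atom‑transfer hydrogenation; the hydride adds Markovnikov to the trisubstituted C6=C7 alkene to give a tertiary C7 radical, which takes the second hydrogen axially so the methyl ends equatorial (sets C7), while the 1,2‑disubstituted propenyl group, which would give a secondary radical, reacts much more slowly.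

Step 8
Reactants: 10 ethyl (1R,2R,4aS,7S,8aR)‑7‑methyl‑4‑oxo‑1‑[(1E)‑prop‑1‑en‑1‑yl]decahydronaphthalene‑2‑carboxylate
Product: 12 ethyl (1R,2S,4aS,7S,8aR)‑7‑methyl‑1‑[(1E)‑prop‑1‑en‑1‑yl]‑4‑{[(trifluoromethyl)sulfonyl]oxy}‑1,2,4a,5,6,7,8,8a‑octahydronaphthalene‑2‑carboxylate, via potassium C3‑enolate 11 (not isolated)
Conditions: KN(SiMe3)2 (1.05 equiv), THF, −78 °C; then PhNTf2, −78 → 0 °C; aq. NH4Cl
Reagents that add atoms: N‑phenylbis(trifluoromethanesulfonimide), O=S(=O)(N(c1ccccc1)S(=O)(=O)C(F)(F)F)C(F)(F)F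
Why: Kinetic deprotonation of the ketone occurs at the C3 methylene and not at the tertiary ring‑fusion C4a–H or the less acidic ester α‑position, and O‑triflation of the enolate fixes the C3=C4 double bond.

Step 9
Reactants: 12 enol triflate (as above)
Product: 13 ethyl (1R,2S,4aS,7S,8aR)‑4,7‑dimethyl‑1‑[(1E)‑prop‑1‑en‑1‑yl]‑1,2,4a,5,6,7,8,8a‑octahydronaphthalene‑2‑carboxylate
Conditions: MeZnCl (from MeMgCl and ZnCl2), Pd(PPh3)4 (5 mol%), THF, 0 °C → rt
Reagents that add atoms: methylzinc chloride, C[Zn]Cl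
Why: Negishi coupling; zerovalent palladium inserts into the vinyl C–O bond, transmetalation and reductive elimination install the C4 methyl group, and the neutral organozinc leaves the ester and the allylic C2–H alone.

Step 10
Reactants: 13 decalin ethyl ester (as above)
Product: 14 [(1R,2S,4aS,7S,8aR)‑4,7‑dimethyl‑1‑[(1E)‑prop‑1‑en‑1‑yl]‑1,2,4a,5,6,7,8,8a‑octahydronaphthalen‑2‑yl]methanol
Conditions: LiAlH4, Et2O, 0 °C; aq. NaOH work‑up
Reagents that add atoms: none
Why: Hydride reduction of the ester to the primary alcohol; going through the alcohol avoids the uncertain partial reduction of a hindered ester.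

Step 11
Reactants: 14 decalin primary alcohol (as above)
Product: 15 (1R,2S,4aS,7S,8aR)‑4,7‑dimethyl‑1‑[(1E)‑prop‑1‑en‑1‑yl]‑1,2,4a,5,6,7,8,8a‑octahydronaphthalene‑2‑carbaldehyde
Conditions: Dess–Martin periodinane, NaHCO3, CH2Cl2, 0 °C → rt
Reagents that add atoms: none
Why: Buffered Dess–Martin oxidation is non‑basic, so the β,γ‑unsaturated aldehyde should neither epimerise at C2 nor move into conjugation; it is used directly in step 20.

Step 12
Reactants: 16 1,4‑dioxaspiro[4.5]dec‑6‑en‑8‑one
Product: 17 (8R)‑1,4‑dioxaspiro[4.5]dec‑6‑en‑8‑ol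
Conditions: RuCl(p‑cymene)[(R,R)‑TsDPEN] [chloro(p‑cymene)((R,R)‑N‑tosyl‑1,2‑diphenylethylenediamine)ruthenium] (1 mol%), HCO2Na, Bu4NCl, CH2Cl2/H2O, rt
Reagents that add atoms: none
Why: Noyori‑type asymmetric transfer hydrogenation; the alkene plays the role of the aryl group of an aryl ketone in the CH/π‑controlled hydride transfer, so the (R,R) catalyst should give the (R) allylic alcohol (sets C4') with 1,2‑selectivity and the ketal intact at neutral pH.

Step 13
Reactants: 17 (8R)‑1,4‑dioxaspiro[4.5]dec‑6‑en‑8‑ol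
Product: 18 tert‑butyl[(8R)‑1,4‑dioxaspiro[4.5]dec‑6‑en‑8‑yloxy]dimethylsilane
Conditions: TBSCl, imidazole, DMF, rt
Reagents that add atoms: tert‑butyldimethylsilyl chloride, CC(C)(C)[Si](C)(C)Cl
Why: Standard silylation of a secondary allylic alcohol; the bulky ether later steers both the aryl addition and the osmylation.

Step 14
Reactants: 18 silyl ether ketal (as above)
Product: 19 (4R)‑4‑[(tert‑butyldimethylsilyl)oxy]cyclohex‑2‑en‑1‑one
Conditions: pyridinium p‑toluenesulfonate (cat.), THF/H2O, 40 °C
Reagents that add atoms: water, O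
Why: Mild acid hydrolysis of the dioxolane unmasks the enone; the conditions are too weak to cleave the silyl ether or eliminate it.

Step 15
Reactants: 20 5‑bromo‑2,4‑dichloropyridine
Product: 21 5‑bromo‑2,4‑bis[2‑(trimethylsilyl)ethoxy]pyridine
Conditions: Me3SiCH2CH2OH (2.4 equiv), NaH (2.5 equiv), DMF, 0 → 70 °C
Reagents that add atoms: 2‑(trimethylsilyl)ethanol, C[Si](C)(C)CCO
Why: Nucleophilic aromatic substitution; the 4‑chloride (para to nitrogen) is displaced first and the 2‑chloride on warming, the 5‑bromide (meta to nitrogen) is not activated, and O‑ versus N‑alkylation cannot arise because oxygen enters as the nucleophile.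

Step 16
Reactants: 21 5‑bromo‑2,4‑bis[2‑(trimethylsilyl)ethoxy]pyridine; 19 (4R)‑4‑[(tert‑butyldimethylsilyl)oxy]cyclohex‑2‑en‑1‑one
Product: 24 5‑{(1S,4R)‑4‑[(tert‑butyldimethylsilyl)oxy]‑1‑[(triethylsilyl)oxy]cyclohex‑2‑en‑1‑yl}‑2,4‑bis[2‑(trimethylsilyl)ethoxy]pyridine, via 5‑lithiopyridine 22 (not isolated), via lithium alkoxide 23 (not isolated)
Conditions: n‑BuLi, Et2O/THF, −78 °C; then 19, −78 °C; then TESOTf, −78 → 0 °C; aq. NaHCO3
Reagents that add atoms: triethylsilyl trifluoromethanesulfonate, CC[Si](CC)(CC)OS(=O)(=O)C(F)(F)F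
Why: Bromine–lithium exchange outruns ring deprotonation; the aryllithium adds 1,2 to the enone along the axial trajectory, which is anti to the pseudo‑axial C4' silyloxy group, so the new C1'–O bond is cis to the C4' oxygen (sets C1'), and the tertiary alkoxide is capped in the same flask.

Step 17
Reactants: 24 cyclohexene bis‑silyl ether (as above)
Product: 25 (1R,2S,3R,6R)‑3‑{4,6‑bis[2‑(trimethylsilyl)ethoxy]pyridin‑3‑yl}‑6‑[(tert‑butyldimethylsilyl)oxy]‑3‑[(triethylsilyl)oxy]cyclohexane‑1,2‑diol
Conditions: OsO4 (5 mol%), N‑methylmorpholine N‑oxide, acetone/H2O, rt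
Reagents that add atoms: N‑methylmorpholine N‑oxide, C[N+]1([O-])CCOCC1; water, O
Why: Catalytic osmylation adds both oxygens suprafacially on the face anti to the two allylic silyloxy groups (the usual anti preference, here reinforced from both sides), setting C2' and C3', and unlike peracids it does not oxidise the pyridine nitrogen.

Step 18
Reactants: 25 cis‑diol (as above)
Product: 28 5‑{(1R,2S,3R,4R)‑4‑[(tert‑butyldimethylsilyl)oxy]‑2,3‑epoxy‑1‑[(triethylsilyl)oxy]cyclohexyl}‑2,4‑bis[2‑(trimethylsilyl)ethoxy]pyridine, via cyclic orthoacetate 26 (not isolated), via chloro acetate 27 (not isolated)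
Conditions: MeC(OMe)3, pyridinium p‑toluenesulfonate (cat.), CH2Cl2, rt; then Me3SiCl, CH2Cl2, rt; then K2CO3, MeOH, 0 °C → rt
Reagents that add atoms: none
Why: Orthoester/halohydrin‑ester conversion of a cis‑diol into the epoxide with net retention; chloride opens the acetoxonium ion with inversion (expected at C3', remote from the quaternary carbon), and after methanolysis the C2' alkoxide displaces chloride with a second inversion, so the epoxide stays on the face of the original diol whichever carbon is attacked.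

Step 19
Reactants: 28 epoxide (as above)
Product: 29 3‑bromo‑5‑{(1R,2S,3R,4R)‑4‑[(tert‑butyldimethylsilyl)oxy]‑2,3‑epoxy‑1‑[(triethylsilyl)oxy]cyclohexyl}‑2,4‑bis[2‑(trimethylsilyl)ethoxy]pyridine
Conditions: N‑bromosuccinimide, MeCN, 0 °C → rt
Reagents that add atoms: N‑bromosuccinimide, O=C1CCC(=O)N1Br
Why: Electrophilic aromatic bromination; C3, ortho to both alkoxy groups, is the only ring position still activated, and the neutral conditions spare the epoxide and silyl ethers.

Step 20
Reactants: 29 3‑bromopyridine (as above); 15 decalin aldehyde (as above)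
Product: 31 {2,4‑bis[2‑(trimethylsilyl)ethoxy]‑5‑[(1R,2S,3R,4R)‑4‑(tert‑butyldimethylsilyloxy)‑2,3‑epoxy‑1‑(triethylsilyloxy)cyclohexyl]pyridin‑3‑yl}[(1R,2S,4aS,7S,8aR)‑4,7‑dimethyl‑1‑[(1E)‑prop‑1‑en‑1‑yl]‑1,2,4a,5,6,7,8,8a‑octahydronaphthalen‑2‑yl]methanol (both carbinol epimers), via 3‑lithiopyridine 30 (not isolated)
Conditions: t‑BuLi (2.1 equiv), Et2O, −78 °C; then 15, −78 °C; aq. NH4Cl
Reagents that add atoms: none
Why: Bromine–lithium exchange at −78 °C is faster than any attack on the epoxide, and the aryllithium stabilised by two flanking alkoxy groups adds to the aldehyde; addition of a metalated 2,4‑dialkoxypyridine to an α‑branched aldehyde is the standard union for 3‑acyl‑4‑hydroxy‑2‑pyridones, and the carbinol epimers converge in step 21.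

Step 21
Reactants: 31 carbinol (as above)
Product: 32 {2,4‑bis[2‑(trimethylsilyl)ethoxy]‑5‑[(1R,2S,3R,4R)‑4‑(tert‑butyldimethylsilyloxy)‑2,3‑epoxy‑1‑(triethylsilyloxy)cyclohexyl]pyridin‑3‑yl}[(1R,2S,4aS,7S,8aR)‑4,7‑dimethyl‑1‑[(1E)‑prop‑1‑en‑1‑yl]‑1,2,4a,5,6,7,8,8a‑octahydronaphthalen‑2‑yl]methanone
Conditions: Dess–Martin periodinane, NaHCO3, CH2Cl2, 0 °C → rt
Reagents that add atoms: none
Why: Buffered Dess–Martin oxidation of the hindered benzylic‑type carbinol gives the aryl ketone without base, so the trans‑diequatorial C2 centre is kept.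

Step 22
Reactants: 32 protected ketone (as above)
Product: 33 3‑{[(1R,2S,4aS,7S,8aR)‑4,7‑dimethyl‑1‑[(1E)‑prop‑1‑en‑1‑yl]‑1,2,4a,5,6,7,8,8a‑octahydronaphthalen‑2‑yl]carbonyl}‑5‑[(1R,2S,3S,4R)‑2,3‑epoxy‑1,4‑dihydroxycyclohexyl]‑4‑hydroxypyridin‑2(1H)‑one (CNP0494338.1)
Conditions: Bu4NF/AcOH (1:1, excess), THF, 0 → 40 °C
Reagents that add atoms: none
Why: Fluoride cleaves both silyl ethers and, by attack at silicon with loss of ethene, both 2‑(trimethylsilyl)ethyl ethers (a vinylogous ester and a lactim ether, as used for nucleobase lactams), and the acetic acid buffer protonates each alkoxide as it forms so the epoxide should not migrate.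

## Compound list

1 | but‑3‑en‑2‑one (methyl vinyl ketone) | CC(=O)C=C | starting material
2 | 2‑[(triisopropylsilyl)oxy]buta‑1,3‑diene | C=CC(=C)O[Si](C(C)C)(C(C)C)C(C)C | intermediate
3 | ethyl (2E)‑4‑oxobut‑2‑enoate | O=C/C=C/C(=O)OCC | starting material
4 | ethyl (1R,6R)‑6‑formyl‑3‑[(triisopropylsilyl)oxy]cyclohex‑3‑ene‑1‑carboxylate (trans) | O=C[C@@H]1CC=C(O[Si](C(C)C)(C(C)C)C(C)C)C[C@H]1C(=O)OCC | intermediate
5 | ethyl (1R,6S)‑6‑[(1E)‑prop‑1‑en‑1‑yl]‑3‑[(triisopropylsilyl)oxy]cyclohex‑3‑ene‑1‑carboxylate | C/C=C/[C@@H]1CC=C(O[Si](C(C)C)(C(C)C)C(C)C)C[C@H]1C(=O)OCC | intermediate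
6 | ethyl (1R,2R)‑5‑oxo‑2‑[(1E)‑prop‑1‑en‑1‑yl]cyclohex‑3‑ene‑1‑carboxylate | C/C=C/[C@@H]1C=CC(=O)C[C@H]1C(=O)OCC | intermediate
7 | 2‑methylbuta‑1,3‑diene (isoprene) | C=CC(C)=C | starting material
8 | ethyl (1R,2R,4aR,8aR)‑7‑methyl‑4‑oxo‑1‑[(1E)‑prop‑1‑en‑1‑yl]‑1,2,3,4,4a,5,8,8a‑octahydronaphthalene‑2‑carboxylate (cis‑fused) | C/C=C/[C@@H]1[C@H]2CC(C)=CC[C@H]2C(=O)C[C@H]1C(=O)OCC | intermediate
9 | ethyl (1R,2R,4aS,8aR)‑7‑methyl‑4‑oxo‑1‑[(1E)‑prop‑1‑en‑1‑yl]‑1,2,3,4,4a,5,8,8a‑octahydronaphthalene‑2‑carboxylate (trans‑fused) | C/C=C/[C@@H]1[C@H]2CC(C)=CC[C@@H]2C(=O)C[C@H]1C(=O)OCC | intermediate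
10 | ethyl (1R,2R,4aS,7S,8aR)‑7‑methyl‑4‑oxo‑1‑[(1E)‑prop‑1‑en‑1‑yl]decahydronaphthalene‑2‑carboxylate | C/C=C/[C@@H]1[C@H]2C[C@@H](C)CC[C@@H]2C(=O)C[C@H]1C(=O)OCC | intermediate
11 | potassium C3=C4 enolate of 10 | C/C=C/[C@@H]1[C@H]2C[C@@H](C)CC[C@@H]2C([O-])=C[C@H]1C(=O)OCC.[K+] | intermediate
12 | ethyl (1R,2S,4aS,7S,8aR)‑7‑methyl‑1‑[(1E)‑prop‑1‑en‑1‑yl]‑4‑{[(trifluoromethyl)sulfonyl]oxy}‑1,2,4a,5,6,7,8,8a‑octahydronaphthalene‑2‑carboxylate | C/C=C/[C@@H]1[C@H]2C[C@@H](C)CC[C@@H]2C(OS(=O)(=O)C(F)(F)F)=C[C@H]1C(=O)OCC | intermediate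
13 | ethyl (1R,2S,4aS,7S,8aR)‑4,7‑dimethyl‑1‑[(1E)‑prop‑1‑en‑1‑yl]‑1,2,4a,5,6,7,8,8a‑octahydronaphthalene‑2‑carboxylate | C/C=C/[C@@H]1[C@H]2C[C@@H](C)CC[C@@H]2C(C)=C[C@H]1C(=O)OCC | intermediate
14 | [(1R,2S,4aS,7S,8aR)‑4,7‑dimethyl‑1‑[(1E)‑prop‑1‑en‑1‑yl]‑1,2,4a,5,6,7,8,8a‑octahydronaphthalen‑2‑yl]methanol | C/C=C/[C@@H]1[C@H]2C[C@@H](C)CC[C@@H]2C(C)=C[C@H]1CO | intermediate
15 | (1R,2S,4aS,7S,8aR)‑4,7‑dimethyl‑1‑[(1E)‑prop‑1‑en‑1‑yl]‑1,2,4a,5,6,7,8,8a‑octahydronaphthalene‑2‑carbaldehyde | C/C=C/[C@@H]1[C@H]2C[C@@H](C)CC[C@@H]2C(C)=C[C@H]1C=O | intermediate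
16 | 1,4‑dioxaspiro[4.5]dec‑6‑en‑8‑one | O=C1C=CC2(CC1)OCCO2 | starting material
17 | (8R)‑1,4‑dioxaspiro[4.5]dec‑6‑en‑8‑ol | O[C@H]1C=CC2(CC1)OCCO2 | intermediate
18 | tert‑butyl[(8R)‑1,4‑dioxaspiro[4.5]dec‑6‑en‑8‑yloxy]dimethylsilane | CC(C)(C)[Si](C)(C)O[C@H]1C=CC2(CC1)OCCO2 | intermediate
19 | (4R)‑4‑[(tert‑butyldimethylsilyl)oxy]cyclohex‑2‑en‑1‑one | CC(C)(C)[Si](C)(C)O[C@H]1C=CC(=O)CC1 | intermediate
20 | 5‑bromo‑2,4‑dichloropyridine | Clc1cc(Cl)c(Br)cn1 | starting material
21 | 5‑bromo‑2,4‑bis[2‑(trimethylsilyl)ethoxy]pyridine | C[Si](C)(C)CCOc1cc(OCC[Si](C)(C)C)c(Br)cn1 | intermediate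
22 | {4,6‑bis[2‑(trimethylsilyl)ethoxy]pyridin‑3‑yl}lithium | C[Si](C)(C)CCOc1cc(OCC[Si](C)(C)C)c([Li])cn1 | intermediate
23 | lithium (1S,4R)‑1‑{4,6‑bis[2‑(trimethylsilyl)ethoxy]pyridin‑3‑yl}‑4‑[(tert‑butyldimethylsilyl)oxy]cyclohex‑2‑en‑1‑olate | C[Si](C)(C)CCOc1cc(OCC[Si](C)(C)C)c(cn1)[C@]2(O[Li])CC[C@@H](O[Si](C)(C)C(C)(C)C)C=C2 | intermediate
24 | 5‑{(1S,4R)‑4‑[(tert‑butyldimethylsilyl)oxy]‑1‑[(triethylsilyl)oxy]cyclohex‑2‑en‑1‑yl}‑2,4‑bis[2‑(trimethylsilyl)ethoxy]pyridine (the two silyloxy groups cis) | C[Si](C)(C)CCOc1cc(OCC[Si](C)(C)C)c(cn1)[C@]2(O[Si](CC)(CC)CC)CC[C@@H](O[Si](C)(C)C(C)(C)C)C=C2 | intermediate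
25 | (1R,2S,3R,6R)‑3‑{4,6‑bis[2‑(trimethylsilyl)ethoxy]pyridin‑3‑yl}‑6‑[(tert‑butyldimethylsilyl)oxy]‑3‑[(triethylsilyl)oxy]cyclohexane‑1,2‑diol (diol anti to both silyloxy groups) | C[Si](C)(C)CCOc1cc(OCC[Si](C)(C)C)c(cn1)[C@]2(O[Si](CC)(CC)CC)CC[C@@H](O[Si](C)(C)C(C)(C)C)[C@H](O)[C@@H]2O | intermediate
26 | cyclic 2‑methoxy‑2‑methyl‑1,3‑dioxolane (orthoacetate) of diol 25, both epimers at the orthoester carbon | C[Si](C)(C)CCOc1cc(OCC[Si](C)(C)C)c(cn1)[C@]2(O[Si](CC)(CC)CC)CC[C@@H](O[Si](C)(C)C(C)(C)C)[C@@H]3OC(C)(OC)O[C@H]23 | intermediate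
27 | C2' acetate, C3' chloride derived from 25: chlorine on the face of the two silyloxy groups (C3' inverted), trans to the acetate | C[Si](C)(C)CCOc1cc(OCC[Si](C)(C)C)c(cn1)[C@]2(O[Si](CC)(CC)CC)CC[C@@H](O[Si](C)(C)C(C)(C)C)[C@@H](Cl)[C@@H]2OC(C)=O | intermediate
28 | 5‑{(1R,2S,3R,4R)‑4‑[(tert‑butyldimethylsilyl)oxy]‑2,3‑epoxy‑1‑[(triethylsilyl)oxy]cyclohexyl}‑2,4‑bis[2‑(trimethylsilyl)ethoxy]pyridine (epoxide anti to both silyloxy groups) | C[Si](C)(C)CCOc1cc(OCC[Si](C)(C)C)c(cn1)[C@]2(O[Si](CC)(CC)CC)CC[C@@H](O[Si](C)(C)C(C)(C)C)[C@@H]3O[C@@H]32 | intermediate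
29 | 3‑bromo‑5‑{(1R,2S,3R,4R)‑4‑[(tert‑butyldimethylsilyl)oxy]‑2,3‑epoxy‑1‑[(triethylsilyl)oxy]cyclohexyl}‑2,4‑bis[2‑(trimethylsilyl)ethoxy]pyridine | C[Si](C)(C)CCOc1c(Br)c(OCC[Si](C)(C)C)c(cn1)[C@]2(O[Si](CC)(CC)CC)CC[C@@H](O[Si](C)(C)C(C)(C)C)[C@@H]3O[C@@H]32 | intermediate
30 | 3‑lithio derivative of 29 (lithium in place of bromine) | C[Si](C)(C)CCOc1c([Li])c(OCC[Si](C)(C)C)c(cn1)[C@]2(O[Si](CC)(CC)CC)CC[C@@H](O[Si](C)(C)C(C)(C)C)[C@@H]3O[C@@H]32 | intermediate
31 | secondary carbinol from 30 and 15 (both epimers at the carbinol carbon; all other centres as in 15 and 28) | C/C=C/[C@@H]1[C@H]2C[C@@H](C)CC[C@@H]2C(C)=C[C@H]1C(O)c1c(OCC[Si](C)(C)C)c(cnc1OCC[Si](C)(C)C)[C@]3(O[Si](CC)(CC)CC)CC[C@@H](O[Si](C)(C)C(C)(C)C)[C@@H]4O[C@@H]43 | intermediate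
32 | aryl ketone: fully protected target (2,4‑bis[2‑(trimethylsilyl)ethoxy]pyridine, C1' triethylsilyl ether, C4' tert‑butyldimethylsilyl ether) | C/C=C/[C@@H]1[C@H]2C[C@@H](C)CC[C@@H]2C(C)=C[C@H]1C(=O)c1c(OCC[Si](C)(C)C)c(cnc1OCC[Si](C)(C)C)[C@]3(O[Si](CC)(CC)CC)CC[C@@H](O[Si](C)(C)C(C)(C)C)[C@@H]4O[C@@H]43 | intermediate
33 | 3‑{[(1R,2S,4aS,7S,8aR)‑4,7‑dimethyl‑1‑[(1E)‑prop‑1‑en‑1‑yl]‑1,2,4a,5,6,7,8,8a‑octahydronaphthalen‑2‑yl]carbonyl}‑5‑[(1R,2S,3S,4R)‑2,3‑epoxy‑1,4‑dihydroxycyclohexyl]‑4‑hydroxypyridin‑2(1H)‑one | C/C=C/[C@@H]1[C@H]2C[C@@H](C)CC[C@@H]2C(C)=C[C@H]1C(=O)c1c(O)c([C@]2(O)CC[C@@H](O)[C@@H]3O[C@@H]32)c[nH]c1=O | target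

## Step count and risk

Total step count: 22. Longest linear sequence: 14 (steps 1–11, then 20–22); the pyridine–cyclohexane branch is 8 steps (12–19) before the union.

**Step 2 (key step).** The most likely failure is insufficient facial discrimination, or loss of regiocontrol if the catalyst also engages the ester carbonyl; a competing Mukaiyama‑type addition with loss of the enol ether is the second concern. The fallback keeps the same two bonds but moves control to two‑point binding. It sets out from 2. N‑Acylation of 1,3‑oxazolidin‑2‑one with ethyl fumaroyl chloride gives ethyl (2E)‑4‑oxo‑4‑(2‑oxo‑1,3‑oxazolidin‑3‑yl)but‑2‑enoate F1. Cycloaddition of F1 with 2 under the copper bis(oxazoline) Lewis acid [Cu(t‑Bu‑box)](SbF6)2, in the antipode that the square‑planar chelate model assigns, should give the imide adduct F2, with the imide now the unambiguous activating group. LiBH4/H2O reduces the imide in the presence of the ethyl ester to the hydroxymethyl compound F3, and Dess–Martin oxidation returns to the route at 4.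

**Step 7.** Chemoselectivity may erode, with the propenyl group also taking up hydrogen, or hydrogen delivery to the C7 radical may discriminate poorly between the axial and equatorial directions. The fallback changes the mechanism from radical to ionic. It sets out from 9: Et3SiH and CF3CO2H in CH2Cl2 at 0 °C protonate only the trisubstituted alkene, because only it gives a tertiary cation, and the silane delivers hydride to C7. It returns at 10 and makes no new compound (F0).

**Step 16.** Facial selectivity of the 1,2‑addition rests on 1,4‑induction and may be modest, and enolisation of the enone by the aryllithium may lower conversion. The fallback sets the cis‑1,4 relation by a concerted cycloaddition, taking over the tactic of Alternative 1. It sets out from 21 and returns at 25.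
- The diol A1 is converted with 2,2‑dimethoxypropane into the bromodiene acetonide F4.
- Lithiated 21 is transmetalated with ZnCl2 and coupled with F4 [Pd(PPh3)4] to the pyridyl diene acetonide F5.
- Singlet oxygen (O2, tetraphenylporphyrin, light, −30 °C) adds across the diene anti to the acetonide to give the endoperoxide F6.
- Diimide saturates the remaining alkene to the dihydro endoperoxide F7.
- Thiourea reduces the O–O bond to the cis‑1,4‑diol acetonide F8.
- TBSCl/imidazole and then TESOTf give the bis‑silyl ether acetonide F9.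
- Mild aqueous acid removes the acetonide to reach 25.

**Step 18.** The halide opening of the acetoxonium ion at a carbon flanked by two oxygenated carbons may be slow, and the chlorosilane stage may cost a 2‑(trimethylsilyl)ethyl or triethylsilyl group. The fallback skips the diol. It sets out from 24: excess mCPBA buffered with NaHCO3 epoxidises the alkene from the face anti to both silyloxy groups and also oxidises the ring nitrogen, giving the epoxide N‑oxide F10. Bis(pinacolato)diboron then removes the N‑oxide oxygen under neutral conditions and the route is rejoined at 28.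

**Step 22.** Under insufficient buffering an alkoxide next to the epoxide may trigger epoxide migration, and cleavage of the second 2‑(trimethylsilyl)ethyl ether from an already anionic pyridone may stall. The fallback splits the unmasking into two mechanistically different stages. It sets out from 32: (Me2N)3S+ Me3SiF2− in DMF at 0 °C cleaves only the two 2‑(trimethylsilyl)ethyl ethers while both carbinols stay silylated, giving the pyridone bis‑silyl ether F11. HF·pyridine buffered with pyridine in THF then removes both silyl ethers without ever forming an alkoxide and arrives at 33.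

## Further compounds

F1 | step 2 | ethyl (2E)‑4‑oxo‑4‑(2‑oxo‑1,3‑oxazolidin‑3‑yl)but‑2‑enoate | CCOC(=O)/C=C/C(=O)N1CCOC1=O
F2 | step 2 | ethyl (1R,6R)‑6‑[(2‑oxo‑1,3‑oxazolidin‑3‑yl)carbonyl]‑3‑[(triisopropylsilyl)oxy]cyclohex‑3‑ene‑1‑carboxylate | O=C(N2CCOC2=O)[C@@H]1CC=C(O[Si](C(C)C)(C(C)C)C(C)C)C[C@H]1C(=O)OCC
F3 | step 2 | ethyl (1R,6R)‑6‑(hydroxymethyl)‑3‑[(triisopropylsilyl)oxy]cyclohex‑3‑ene‑1‑carboxylate | OC[C@@H]1CC=C(O[Si](C(C)C)(C(C)C)C(C)C)C[C@H]1C(=O)OCC
F0 | step 7 | none | none
F4 | step 16 | (3aS,7aS)‑4‑bromo‑2,2‑dimethyl‑3a,7a‑dihydro‑1,3‑benzodioxole | BrC1=CC=C[C@@H]2OC(C)(C)O[C@@H]21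
F5 | step 16 | 5‑[(3aR,7aS)‑2,2‑dimethyl‑3a,7a‑dihydro‑1,3‑benzodioxol‑4‑yl]‑2,4‑bis[2‑(trimethylsilyl)ethoxy]pyridine | C[Si](C)(C)CCOc1cc(OCC[Si](C)(C)C)c(cn1)C2=CC=C[C@@H]3OC(C)(C)O[C@@H]32
F6 | step 16 | endoperoxide of F5 bridging C1' and C4', anti to the acetonide | C[Si](C)(C)CCOc1cc(OCC[Si](C)(C)C)c(cn1)[C@]23OO[C@H](C=C2)[C@@H]4OC(C)(C)O[C@@H]43
F7 | step 16 | 5',6'‑dihydro derivative of endoperoxide F6 | C[Si](C)(C)CCOc1cc(OCC[Si](C)(C)C)c(cn1)[C@]23OO[C@H](CC2)[C@@H]4OC(C)(C)O[C@@H]43
F8 | step 16 | cis‑1',4'‑diol with 2',3'‑acetonide on the opposite face (from F7 by O–O reduction) | C[Si](C)(C)CCOc1cc(OCC[Si](C)(C)C)c(cn1)[C@]2(O)CC[C@@H](O)[C@@H]3OC(C)(C)O[C@@H]32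
F9 | step 16 | C1' triethylsilyl, C4' tert‑butyldimethylsilyl ether of F8 (the 2',3'‑acetonide of 25) | C[Si](C)(C)CCOc1cc(OCC[Si](C)(C)C)c(cn1)[C@]2(O[Si](CC)(CC)CC)CC[C@@H](O[Si](C)(C)C(C)(C)C)[C@@H]3OC(C)(C)O[C@@H]32
F10 | step 18 | pyridine N‑oxide of epoxide 28 | C[Si](C)(C)CCOc1cc(OCC[Si](C)(C)C)c(c[n+]1[O-])[C@]2(O[Si](CC)(CC)CC)CC[C@@H](O[Si](C)(C)C(C)(C)C)[C@@H]3O[C@@H]32
F11 | step 22 | C1' triethylsilyl, C4' tert‑butyldimethylsilyl ether of 33 | C/C=C/[C@@H]1[C@H]2C[C@@H](C)CC[C@@H]2C(C)=C[C@H]1C(=O)c1c(O)c([C@]2(O[Si](CC)(CC)CC)CC[C@@H](O[Si](C)(C)C(C)(C)C)[C@@H]3O[C@@H]32)c[nH]c1=O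
A1 | alternative 1 | (1S,2S)‑3‑bromocyclohexa‑3,5‑diene‑1,2‑diol | O[C@H]1C=CC=C(Br)[C@H]1O
A2 | alternative 1 | 5‑[(3aR,7aS)‑2,2‑dimethyl‑3a,7a‑dihydro‑1,3‑benzodioxol‑4‑yl]‑2,4‑bis(methoxymethoxy)pyridine | COCOc1cc(OCOC)ncc1C2=CC=C[C@@H]3OC(C)(C)O[C@@H]32
A3 | alternative 1 | endoperoxide of A2 bridging C1' and C4', anti to the acetonide | COCOc1cc(OCOC)ncc1[C@]12OO[C@H](C=C1)[C@@H]3OC(C)(C)O[C@@H]32
A4 | alternative 2 | 6‑[(1R,2S,4aS,7S,8aR)‑4,7‑dimethyl‑1‑[(1E)‑prop‑1‑en‑1‑yl]‑1,2,4a,5,6,7,8,8a‑octahydronaphthalen‑2‑yl]‑2,2‑dimethyl‑4H‑1,3‑dioxin‑4‑one | C/C=C/[C@@H]1[C@H]2C[C@@H](C)CC[C@@H]2C(C)=C[C@H]1C3=CC(=O)OC(C)(C)O3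
A5 | alternative 2 | acylketene from A4 (decalin‑2‑yl 3‑oxopropenoyl ketene) | C/C=C/[C@@H]1[C@H]2C[C@@H](C)CC[C@@H]2C(C)=C[C@H]1C(=O)C=C=O
A6 | alternative 2 | methyl (2Z)‑3‑amino‑2‑[(1R,2S,3R,4R)‑4‑(tert‑butyldimethylsilyloxy)‑2,3‑epoxy‑1‑(trimethylsilyloxy)cyclohexyl]prop‑2‑enoate | N/C=C(\C(=O)OC)[C@]2(O[Si](C)(C)C)CC[C@@H](O[Si](C)(C)C(C)(C)C)[C@@H]3O[C@@H]32
A7 | alternative 2 | C1' trimethylsilyl, C4' tert‑butyldimethylsilyl ether of 33 | C/C=C/[C@@H]1[C@H]2C[C@@H](C)CC[C@@H]2C(C)=C[C@H]1C(=O)c1c(O)c([C@]2(O[Si](C)(C)C)CC[C@@H](O[Si](C)(C)C(C)(C)C)[C@@H]3O[C@@H]32)c[nH]c1=O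
A8 | alternative 3 | 4‑methylcyclohexanone | CC1CCC(=O)CC1
A9 | alternative 3 | methyl (2Z,4E)‑2‑propanoylhexa‑2,4‑dienoate | C/C=C/C=C(/C(=O)CC)C(=O)OC
A10 | alternative 3 | methyl 4,7‑dimethyl‑3‑oxo‑1‑[(1E)‑prop‑1‑en‑1‑yl]‑1,2,3,5,6,7,8,8a‑octahydronaphthalene‑2‑carboxylate with C1, C2, C7 and C8a as in 33 | C/C=C/[C@@H]1[C@H]2C[C@@H](C)CCC2=C(C)C(=O)[C@H]1C(=O)OC
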